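**One-step ledger.** In a one-step world every mole of starting material lost would stand as target, and your books would hold two entries. These flasks hold a third, the over-reaction product.

all flasks: free catalyst 16 mol%

| run | starting material | remark | time |
|---|---|---|---|
| Saturday's | 0.44 M | the very flask that is asked about, followed so far |  |
| Friday's | 0.22 M | run made earlier |  |
| flask | 0.44 M |  | 8.0 h |

Saturday's run (percent of the starting material charged)

| time / min | target / % | over-reaction product / % |
|---|---|---|
| 8.00 | 1.9 | 1.4 |
| 12.0 | 1.3 | 0 |
| 20.0 | 2.5 | 0 |
| 25.0 | 2.8 | 0 |
| 40.0 | 6.4 | 2.4 |
| 60.0 | 6.7 | 1.7 |
| 90.0 | 9.7 | 2.7 |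

Friday's run (percent of the starting material charged)

| time / h | target / % | over-reaction product / % |
|---|---|---|
| 0.250 | 1.2 | 1.1 |
| 0.417 | 2.5 | 0 |
| 0.667 | 2.9 | 1.4 |
| 0.833 | 3.6 | 0.1 |
| 1.33 | 4.9 | 0 |
| 2.00 | 6.9 | 2.1 |
| 3.00 | 9.3 | 6.0 |

(scatter of a reading: 1 percentage point)

1. amount of target in the flask at 8.0 h, in percent of the starting material charged
2. amount of over-reaction product in the flask at 8.0 h, in percent of the starting material charged



**Reading the wear.** Target climbs roughly in a line, so its area against time is a triangle. That gives the wear constant w, over-reaction product gained per hour per unit of target standing, 0.430 h⁻¹ from Friday's last reading. Saturday's flask, at twice the concentration, reads 0.371 h⁻¹. Given the scatter, I take w as independent of the charge.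

**My books.** The zero of the scale is balance: target made equals target worn, so target stands at feed over w. Saturday's fractional feed f, read at its last point, is 0.0827 h⁻¹. Held for 8.0 h, it leaves 51.6% starting material. My estimate for this flask at 8.0 h is then target at balance, 9.92%, and by subtraction 38.5% over-reaction product.

**The forecast.** It gives 13% target and 32% over-reaction product, with the warning “Any catalyst loss would lower these values”. Its target is higher than mine, and its over-reaction product lower.

**The flask.** It gives 8.46% target and 33.2% over-reaction product, so the forecast stands within its margins. Left standing, this flask's target has moved by 5 points at 16.2 h.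

    starting material + free catalyst → catalyst intermediate (k = 2.08 M⁻¹ h⁻¹)
    catalyst intermediate → free catalyst + target (k = 4.10 h⁻¹)
    target → over-reaction product (k = 0.418 h⁻¹)
    2 free catalyst → spent catalyst (k = 2.47 M⁻¹ h⁻¹)

**Closing books.** Without the step from target to over-reaction product, this flask holds 41.6% target, not 8.46%. Those 33 percentage points are 36% of what is missing from a full yield of target, and 58% of the charge is still starting material at 8.00 h. Here, w times the geometric mean of the falling target gives 18 points over-reaction product between 4.00 h and 8.00 h; the flask gains 18 points.

**Left longer.** For the flask left until 20.0 h, where target stands at 2.51%, the same reckoning from 8.00 h gives 24 points more over-reaction product. The computed gain is 23 points, which brings over-reaction product to 56.6%.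

The readings were generated by integration for an exercise, noise included.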